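**Assumption:** all‑E geranylgeraniol and all‑Z arachidonic acid are bought as such; the ring stereocentre of the target is (S); the binaphthyl axis cannot be written in plain SMILES, so (R) is carried in the names; compounds are numbered in the order of the forward steps.

## Retrosynthetic overview

- Target ⇒ retro proton‑initiated terminal monocyclisation (open the ring CH–CMe2 bond back to the terminal isopropylidene and the 10,11‑olefin) ⇒ acyclic (2E,6E,10E)‑geranylgeranyl arachidonate. The ring and the only stereocentre are made together in the last step by a chiral proton source.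
- Geranylgeranyl arachidonate ⇒ ester C–O ⇒ (2E,6E,10E)‑geranylgeraniol + arachidonic acid.
- Chiral proton source, (R)‑BINOL mono(2‑fluorobenzyl) ether·SnCl4 ⇒ (R)‑BINOL + 2‑fluorobenzyl bromide.
- Ring order: one ring only (the 2,6,6‑trimethylcyclohex‑2‑ene), formed last.

## Route

**Step 1**
Reactants: 1 (2E,6E,10E)-geranylgeraniol; 2 arachidonic acid, (5Z,8Z,11Z,14Z)-icosa-5,8,11,14-tetraenoic acid
Product: 5 (2E,6E,10E)-geranylgeranyl (5Z,8Z,11Z,14Z)-icosa-5,8,11,14-tetraenoate, via O-acylisourea 3 (not isolated), via N-acylpyridinium ion 4 (not isolated)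
Conditions: DCC (1.1 eq), DMAP (0.1 eq), CH2Cl2, 0 °C → rt, Ar, dark
Reagents that add atoms: none
Why: Steglich esterification; DCC activates the acid as the O‑acylisourea and DMAP transfers the acyl group to the primary allylic alcohol under neutral conditions at or below rt, so neither the skipped Z‑tetraene nor the E‑trisubstituted olefins isomerise, and no stereocentre is involved.

**Step 2**
Reactants: 6 (R)-1,1'-bi-2-naphthol; 7 2-fluorobenzyl bromide
Product: 8 (R)-2'-[(2-fluorobenzyl)oxy]-1,1'-binaphthalen-2-ol
Conditions: K2CO3 (1.0 eq), acetone, reflux, 16 h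
Reagents that add atoms: none
Why: Williamson mono‑O‑alkylation with one equivalent of base and halide; the second naphthol is more hindered after the first alkylation, so the mono‑ether predominates and is separated from bis‑ether and recovered 6, and the configurationally stable biaryl axis keeps its (R) configuration.

**Step 3**
Reactants: 5 (2E,6E,10E)-geranylgeranyl (5Z,8Z,11Z,14Z)-icosa-5,8,11,14-tetraenoate
Product: 10 (2E,6E)-3,7-dimethyl-9-[(1S)-2,6,6-trimethylcyclohex-2-en-1-yl]nona-2,6-dien-1-yl (5Z,8Z,11Z,14Z)-icosa-5,8,11,14-tetraenoate (target), via monocyclic tertiary cation 9 (not isolated)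
Conditions: 8 (2.2 eq), SnCl4 (2.0 eq), toluene, −78 °C, 30 min; then 5 (0.02 M), −78 °C, 48 h, Ar, dark; sat. aq NaHCO3 at −78 °C; SiO2 then reversed‑phase HPLC (8 recovered)
Reagents that add atoms: none
Why: Proposed new method: the SnCl4‑acidified naphthol proton of the chiral LBA is delivered to C‑14 of the most exposed, non‑deactivated terminal isopropylidene of 5 while the 10,11‑olefin attacks C‑15 through a chair transition state in the binaphthyl pocket, so the ring and its stereocentre are formed in one event, in the (S) sense (the "normal", ambrox‑type 5α‑H A‑ring that (R)‑configured LBAs are expected to give); cation 9 then loses the axial ring‑CH2 proton (endo, Zaitsev) to the [ArO–SnCl4]⁻ counter‑ion in toluene at −78 °C faster than the 6,7‑olefin can close a second ring, while the cis‑1,2‑disubstituted arachidonate olefins (secondary cations) and the acyloxy‑deactivated 2,3‑olefin are not protonated and primary allylic carboxylates are stable to strong acid at this temperature; the closest known reaction type is the Yamamoto–Ishihara LBA‑induced enantioselective protonative polyene cyclisation, in which chiral LBAs close only the A ring of polyprenoids enantioselectively and leave monocyclic olefins that need a second, stronger achiral acid to cyclise further.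

## Compound list

1 | (2E,6E,10E)-geranylgeraniol, (2E,6E,10E)-3,7,11,15-tetramethylhexadeca-2,6,10,14-tetraen-1-ol | CC(C)=CCC/C(C)=C/CC/C(C)=C/CC/C(C)=C/CO | starting material
2 | arachidonic acid, (5Z,8Z,11Z,14Z)-icosa-5,8,11,14-tetraenoic acid | CCCCC/C=C\C/C=C\C/C=C\C/C=C\CCCC(=O)O | starting material
3 | O-arachidonoyl-N,N'-dicyclohexylisourea | CCCCC/C=C\C/C=C\C/C=C\C/C=C\CCCC(=O)OC(=NC1CCCCC1)NC1CCCCC1 | intermediate
4 | 1-arachidonoyl-4-(dimethylamino)pyridinium ion | CCCCC/C=C\C/C=C\C/C=C\C/C=C\CCCC(=O)[n+]1ccc(N(C)C)cc1 | intermediate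
5 | (2E,6E,10E)-geranylgeranyl (5Z,8Z,11Z,14Z)-icosa-5,8,11,14-tetraenoate | CCCCC/C=C\C/C=C\C/C=C\C/C=C\CCCC(=O)OC/C=C(\C)CC/C=C(\C)CC/C=C(\C)CCC=C(C)C | intermediate
6 | (R)-1,1'-bi-2-naphthol | Oc1ccc2ccccc2c1-c1c(O)ccc2ccccc12 | starting material
7 | 2-fluorobenzyl bromide | Fc1ccccc1CBr | starting material
8 | (R)-2'-[(2-fluorobenzyl)oxy]-1,1'-binaphthalen-2-ol (recoverable chiral ligand) | Oc1ccc2ccccc2c1-c1c(OCc2ccccc2F)ccc2ccccc12 | intermediate
9 | monocyclic tertiary cation: (R)-configured 2,2,6-trimethylcyclohexyl C‑6 cation carrying the full ester chain | CCCCC/C=C\C/C=C\C/C=C\C/C=C\CCCC(=O)OC/C=C(\C)CC/C=C(\C)CC[C@@H]1[C+](C)CCCC1(C)C | intermediate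
10 | (2E,6E)-3,7-dimethyl-9-[(1S)-2,6,6-trimethylcyclohex-2-en-1-yl]nona-2,6-dien-1-yl (5Z,8Z,11Z,14Z)-icosa-5,8,11,14-tetraenoate | CCCCC/C=C\C/C=C\C/C=C\C/C=C\CCCC(=O)OC/C=C(\C)CC/C=C(\C)CC[C@@H]1C(C)=CCCC1(C)C | target

## Step count and risks

Total step count: 3. Steps 1 and 3 are the main line; step 2 makes the recoverable chiral proton source.
Longest linear sequence: 2.

**Most likely to fail, in order**

1. **Step 3.** Possible failures:
   - a second ring closes through the 6,7‑olefin (bicyclic isomers);
   - the cation loses a methyl proton (exocyclic isomer) or the ring CH proton (tetrasubstituted olefin, which destroys the stereocentre);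
   - the ester carbonyl ties up the tin;
   - the isomeric C40 esters are hard to separate;
   - the ee is likely to stop near the 85–90 % typical of LBA A‑ring closures, so a chiral‑phase HPLC polish is needed;
   - the sense of induction is assigned by analogy and must be confirmed on the first run by chiral HPLC or rotation.

   Fallback, setting out from 1 and coming back at 10: silylate 1 (TBDPSCl, imidazole, DMF) to geranylgeranyl tert‑butyldiphenylsilyl ether F1. Treat F1 with the same (R)‑LBA (8, SnCl4, toluene, −78 °C) to give the (S)‑monocyclic silyl ether F2. At this C20 stage there is no Lewis‑basic acyl chain and no skipped tetraene, so F2 can be freed from exo‑olefin and bicyclic isomers on AgNO3‑silica. TBAF in THF then gives the (S)‑monocyclic diterpenol F3, whose ee can be polished by chiral HPLC. DCC/DMAP coupling of F3 with 2 (through 3 and 4) gives 10. This moves the cyclisation ahead of the acylation instead of making it the end‑game.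

2. **Step 1.** Possible failures are N‑acylurea formation and autoxidation of the activated arachidonate. Fallback, setting out from 1 and coming back at 5: convert 1 with PBr3 in Et2O at 0 °C into (2E,6E,10E)‑geranylgeranyl bromide F4, then alkylate the caesium salt of 2 (Cs2CO3, DMF, rt) with F4 to give 5. The C–O bond is then made by SN2 at the allylic carbon and the acid is never activated.

3. **Step 2.** Possible failure is a statistical mixture of mono‑ether, bis‑ether and 6. Fallback, setting out from 6 and coming back at 8: mono‑acylate 6 (pivaloyl chloride, Et3N, MeCN, 0 °C) to (R)‑2'‑hydroxy‑1,1'‑binaphthalen‑2‑yl pivalate F5. Alkylate the remaining naphthol with 7 (K2CO3, acetone, reflux) to (R)‑2'‑[(2‑fluorobenzyl)oxy]‑1,1'‑binaphthalen‑2‑yl pivalate F6. Cleave the pivalate (KOH, MeOH/THF, then dilute HCl) to give 8. Desymmetrisation by protection replaces the statistical alkylation.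

## Further compounds

F1 | step 3 | (2E,6E,10E)-geranylgeranyl tert-butyldiphenylsilyl ether | CC(C)=CCC/C(C)=C/CC/C(C)=C/CC/C(C)=C/CO[Si](c1ccccc1)(c1ccccc1)C(C)(C)C
F2 | step 3 | tert-butyl{[(2E,6E)-3,7-dimethyl-9-[(1S)-2,6,6-trimethylcyclohex-2-en-1-yl]nona-2,6-dien-1-yl]oxy}diphenylsilane | CC(C)(C)[Si](OC/C=C(\C)CC/C=C(\C)CC[C@@H]1C(C)=CCCC1(C)C)(c1ccccc1)c1ccccc1
F3 | step 3 | (2E,6E)-3,7-dimethyl-9-[(1S)-2,6,6-trimethylcyclohex-2-en-1-yl]nona-2,6-dien-1-ol | OC/C=C(\C)CC/C=C(\C)CC[C@@H]1C(C)=CCCC1(C)C
F4 | step 1 | (2E,6E,10E)-geranylgeranyl bromide | CC(C)=CCC/C(C)=C/CC/C(C)=C/CC/C(C)=C/CBr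
F5 | step 2 | (R)-2'-hydroxy-1,1'-binaphthalen-2-yl pivalate | CC(C)(C)C(=O)Oc1ccc2ccccc2c1-c1c(O)ccc2ccccc12
F6 | step 2 | (R)-2'-[(2-fluorobenzyl)oxy]-1,1'-binaphthalen-2-yl pivalate | CC(C)(C)C(=O)Oc1ccc2ccccc2c1-c1c(OCc2ccccc2F)ccc2ccccc12
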